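**Remark (assumptions).** Side-chain carbons are numbered C1'–C40' from the ring. The single stereocentre is C35' and is (S) by CIP (tail branch C36' > ring-side branch C34' > CH3 > H). (all-E)-Solanesol **1**, 2,3,4,5-tetramethoxytoluene **3** and prenyl bromide **10** are taken as commercial.

## The problem

The target is a 2,3-dimethoxy-5-methyl-1,4-benzoquinone whose C6 carries a C50 chain of ten isoprene units. Units 1–8 are (E)-trisubstituted olefins, unit 9 (C33'–C36') is saturated and holds the only stereocentre (C35', S), and unit 10 is an isopropylidene. The hard part is that one saturated, stereodefined unit must be placed among nine otherwise identical trisubstituted olefins, 34 carbons from the ring, with no heteroatom or second stereocentre nearby to relay control. Eight olefin geometries must also be delivered pure, and the ring–C1' bond must be made without moving or isomerising the Δ2' olefin. The quinone does not tolerate organometallics, hydrides or Ru–H, and the skipped polyene does not tolerate strong acid (cation–olefin cyclisation) or unselective electrophilic oxidants.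

The enabling feature is a coincidence of atoms. C34', C35', the C35' methyl and C36' of the target are exactly the terminal isopropylidene C34'=C35'(CH3)2 of an all-E C45 solanesyl chain attached through C1' to ring carbon C6, with C36' being its (E)-methyl. That chain already contains all eight E-olefins. A hydroxyl on C36' makes C34'=C35' the only allylic-alcohol olefin of nine, so a hydroxyl-directed asymmetric hydrogenation can select that olefin and set C35' in one operation. The chain is therefore edited at its terminus rather than built.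

## Retrosynthesis

**13 ⇒ 12.** The two quinone carbonyls (ring C1, C4) are traced back to two aryl methyl ethers. The quinone would not survive a Grignard reagent, Ru–H or an arylcopper reagent, whereas the fully substituted tetramethoxybenzene of **12** is inert to all of them and also caps the α-terminus of the chain. Only one para-quinone can form from **12**, because the other para pairs are OMe/CH3 and OMe/alkyl. The forward step is an oxidative demethylation that must spare nine olefins.

**12 ⇒ 9 + 10.** The C36'–C37' bond is cut. This sp3–sp3 bond lies one atom away from the stereocentre, so C35' is not involved in its formation. A cut at C35'–C36' or C34'–C35' would form a bond at the stereocentre, and a cut at C32'–C33' would require a C40 all-E linker to be built. The cut chosen removes a commercial C5 piece (**10**) and leaves the solanesyl carbon skeleton C1'–C36' intact in bromide **9**. The forward reaction must attack the CH2 terminus (α, SN2) of the prenyl electrophile.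

**9 ⇒ 8 ⇒ 7 (key).** After exchange of Br for OH, the two C–H bonds at C34' and C35' are removed. Alcohol **8** becomes the (E)-allylic alcohol **7**, which has no stereocentre and is again a regular all-E polyprenyl chain of nine identical units. The forward reaction must reduce one olefin of nine on one enantioface. The C36' hydroxyl provides the chemoselectivity, and the chiral Ru–diphosphine the facial selectivity.

**7 ⇒ 6.** The C36'–O bond is removed, which returns the unfunctionalised solanesyl arene **6**. The (E)-CH3 of the terminal isopropylidene is the only primary allylic C–H cis to a vinylic hydrogen in the molecule, which is the position that selenium dioxide oxidises. Building the allylic alcohol by olefination instead would first require truncating the chain (kept as a fallback).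

**6 ⇒ 2 + 3; 2 ⇒ 1.** The ring C6–C1' bond is cut into the arylcopper reagent **5** (from **3** via aryllithium **4**) and solanesyl bromide **2**, itself from solanesol **1**. An arylcopper reagent alkylates a primary allylic bromide at CH2 with retention of the Δ2' geometry. A Friedel–Crafts allylation would risk E/Z leakage and chroman formation.

## Roads not taken

**Alternative 1:** The most obvious plan cuts C32'–C33' and the ring–C1' bond and assembles the chain. (R)-Citronellyl bromide **A1** would alkylate the carbanion of the ω-phenylsulfonyl all-E octaprenyl benzyl ether **A2**. Reductive removal of sulfonyl and benzyl would give the C50 alcohol **A3**, which would be brominated, coupled with **5** and oxidised as in steps 2 and 7. The stereocentre is secure because it comes from the chiral pool. However, **A2** must itself be assembled from two C20 halves, each needing its own terminal allylic oxidation, so the terminal-oxidation problem is met twice. Each sulfone alkylation and desulfonylation cycle activates an allylic position and risks olefin migration or E/Z erosion. The sequence would be about twice as long as the chosen one, which never touches an internal olefin.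

**Alternative 2:** The quinone ring could be made last by strain release. The ring bonds C1–C6 and C4–C5 are cut so that C1–C4 with both methoxyls come from dimethyl squarate **A4**, and C5 (with its methyl) and C6 come from an alkenyl unit. Lithiation of vinyl iodide **A5** and addition to **A4** would give the 4-alkenyl-4-hydroxycyclobutenone **A6**. Thermolysis (4π ring opening to a dienylketene, 6π closure, tautomerisation) and air oxidation would give **13**. This solves only the ring–chain junction, which is not the hard part. The complete C50 chain would still be needed, now as a 2-iodo-1,4-diene, which costs extra steps for propynylation, hydrometalation and iodination plus α-terminus protection during chain editing. The vinyllithium would sit next to the doubly allylic C1'H2, and the 1,5-polyene would be heated to about 140 °C. In the chosen plan, commercial **3** supplies the ring in one step.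

**Alternative 3:** The C34'–C35' bond could be cut at the stereocentre. The Grignard reagent **A8** would be made from **6** by terminal oxidative cleavage, reduction, bromination and magnesium insertion. It would displace (S)-sulcatyl tosylate **A7** with inversion under copper catalysis. This uses a chiral-pool C8 piece, but substitution at an unactivated secondary tosylate competes with elimination and partial loss of configuration. The terminal cleavage faces the same site-selectivity problem as the chosen allylic oxidation and needs about four more operations. Hydrogenating an achiral allylic alcohol is shorter and keeps bond formation away from the stereocentre.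

Key step: step 4

## Route

**Step 1**
Reactants: 1 (all-E)-solanesol
Product: 2 (all-E)-solanesyl bromide
Conditions: PBr3 (0.4 equiv), pyridine (cat.), Et2O–hexane, −10 to 0 °C
Reagents that add atoms: phosphorus tribromide, BrP(Br)Br
Why: Conversion of a primary allylic alcohol into its bromide by PBr3 (SN2 at C1 through the phosphite ester); low temperature and a trace of pyridine limit allylic transposition and E/Z leakage at Δ2.

**Step 2**
Reactants: 2 (all-E)-solanesyl bromide; 3 2,3,4,5-tetramethoxytoluene
Product: 6 1,2,3,4-tetramethoxy-5-methyl-6-[(all-E)-solanesyl]benzene, via 6-lithio-2,3,4,5-tetramethoxytoluene 4 (not isolated), via arylcopper reagent 5 (not isolated)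
Conditions: 3, n-BuLi, TMEDA, hexane–THF, 0 °C; CuBr·SMe2, THF, −78 to −40 °C; then 2, −78 to 0 °C
Reagents that add atoms: none
Why: Directed ortho-lithiation at the only ring C–H of 3 (next to OMe), transmetalation to copper and SN2 allylation at the CH2 terminus of the primary allylic bromide; this arylcopper–polyprenyl bromide coupling is the established way to ubiquinol dimethyl ethers and keeps the Δ2' olefin E.

**Step 3**
Reactants: 6 1,2,3,4-tetramethoxy-5-methyl-6-[(all-E)-solanesyl]benzene
Product: 7 (34'E)-36'-hydroxy derivative of 6 (terminal (E)-allylic alcohol)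
Conditions: SeO2 (0.3–0.5 equiv), t-BuOOH (3 equiv), salicylic acid (0.1 equiv), CH2Cl2, 0 °C to rt, stopped at partial conversion, 6 recovered and recycled
Reagents that add atoms: tert-butyl hydroperoxide, CC(C)(C)OO (terminal source of the oxygen atom), relayed by catalytic selenium dioxide, O=[Se]=O
Why: Sharpless SeO2/t-BuOOH allylic oxidation (ene reaction, then [2,3]-sigmatropic shift) functionalises the allylic carbon cis to the vinylic H; at the terminal isopropylidene this is the unhindered (E)-CH3 and gives the (E)-primary allylic alcohol, whereas at the eight internal olefins the corresponding position is a hindered chain CH2, which should favour the terminus.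

**Step 4**
Reactants: 7 (34'E)-36'-hydroxy derivative of 6
Product: 8 (35'S)-34',35'-dihydro alcohol [(2S)-2-methyl-alkan-1-ol terminus]
Conditions: Ru(OAc)2[(S)-BINAP] (1–2 mol %), H2 (30–100 atm), MeOH–CH2Cl2 4:1, 20–25 °C
Reagents that add atoms: none
Why: This is the Noyori Ru(II)–BINAP dicarboxylate hydrogenation of an allylic alcohol: carboxylate-assisted heterolysis of H2 gives a Ru monohydride, the C36' hydroxyl binds to Ru and holds the C34'=C35' olefin in a chelate, and hydride insertion followed by protonolysis/hydrogenolysis delivers both hydrogens to one face. The closest known reactions are geraniol to citronellol, the α-terminal reduction of long polyprenols in the presence of many remote trisubstituted olefins, and the reduction of (E)-2-methyl-2-alken-1-ols to 2-methylalkanols. No ring is closed. The one new stereocentre, C35', is controlled only by the axial chirality of the ligand, since 7 is achiral. (S)-BINAP is chosen because it adds H2 to the same face of the C=C–C–O unit as in geraniol to (R)-citronellol and in tiglic acid to (S)-2-methylbutanoic acid, which here corresponds to (35'S). The step needs chemoselectivity for one olefin of nine; this is secured by the single free hydroxyl, because the eight trialkyl olefins and the arene have no group that binds Ru and isolated trisubstituted olefins are not reduced by this catalyst. The olefin geometry is secured by the E-specific oxidation of step 3.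

**Step 5**
Reactants: 8 (35'S)-alcohol
Product: 9 (35'S)-36'-bromide
Conditions: CBr4, PPh3, CH2Cl2, 0 °C
Reagents that add atoms: carbon tetrabromide, BrC(Br)(Br)Br
Why: Appel bromination of a primary alcohol (SN2 at C36' of the alkoxyphosphonium ion) under neutral conditions that leave the olefins and the arene alone; C35' is not a reacting centre.

**Step 6**
Reactants: 9 (35'S)-36'-bromide; 10 prenyl bromide
Product: 12 1-[(2E,6E,10E,14E,18E,22E,26E,30E,35S)-3,7,11,15,19,23,27,31,35,39-decamethyltetraconta-2,6,10,14,18,22,26,30,38-nonaen-1-yl]-2,3,4,5-tetramethoxy-6-methylbenzene, via Grignard reagent 11 (not isolated)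
Conditions: Mg (I2-activated), THF, 40 °C; then added rapidly to 10 (2 equiv), Li2CuCl4 (5 mol %), THF, −40 to 0 °C
Reagents that add atoms: none
Why: Kochi-type copper-catalysed coupling of an alkyl Grignard reagent with an allylic halide; with Li2CuCl4 in THF and fast addition the dialkylcuprate pathway gives α (SN2) attack at the CH2 of prenyl bromide, helped by the fully substituted γ-carbon. The C35'–H is not acidic, so the stereocentre is carried through unchanged.

**Step 7**
Reactants: 12 tetramethoxyarene with the complete chain
Product: 13 target quinone, 2,3-dimethoxy-5-methyl-6-[(2E,6E,10E,14E,18E,22E,26E,30E,35S)-3,7,11,15,19,23,27,31,35,39-decamethyltetraconta-2,6,10,14,18,22,26,30,38-nonaen-1-yl]cyclohexa-2,5-diene-1,4-dione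
Conditions: CAN (2.5 equiv), MeCN–CH2Cl2–H2O, 0 °C
Reagents that add atoms: water, O
Why: Ceric ammonium nitrate oxidative demethylation of a hydroquinone dimethyl ether, the usual last step of ubiquinone syntheses; the only para pair of methoxyls (those flanking the methyl and the chain) becomes the p-quinone with oxygen from water, and the reaction is fast at 0 °C so the trisubstituted olefins and C35' are not affected.

## Compound list

1 | (all-E)-solanesol, (2E,6E,10E,14E,18E,22E,26E,30E)-3,7,11,15,19,23,27,31,35-nonamethylhexatriaconta-2,6,10,14,18,22,26,30,34-nonaen-1-ol | OC/C=C(\C)CC/C=C(\C)CC/C=C(\C)CC/C=C(\C)CC/C=C(\C)CC/C=C(\C)CC/C=C(\C)CC/C=C(\C)CCC=C(C)C | starting material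
2 | (all-E)-solanesyl bromide | BrC/C=C(\C)CC/C=C(\C)CC/C=C(\C)CC/C=C(\C)CC/C=C(\C)CC/C=C(\C)CC/C=C(\C)CC/C=C(\C)CCC=C(C)C | intermediate
3 | 2,3,4,5-tetramethoxytoluene (1,2,3,4-tetramethoxy-5-methylbenzene) | Cc1cc(OC)c(OC)c(OC)c1OC | starting material
4 | 6-lithio-2,3,4,5-tetramethoxytoluene | [Li]c1c(C)c(OC)c(OC)c(OC)c1OC | intermediate
5 | (2,3,4,5-tetramethoxy-6-methylphenyl)copper | [Cu]c1c(C)c(OC)c(OC)c(OC)c1OC | intermediate
6 | 1,2,3,4-tetramethoxy-5-methyl-6-[(all-E)-solanesyl]benzene | COc1c(OC)c(OC)c(C/C=C(\C)CC/C=C(\C)CC/C=C(\C)CC/C=C(\C)CC/C=C(\C)CC/C=C(\C)CC/C=C(\C)CC/C=C(\C)CCC=C(C)C)c(C)c1OC | intermediate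
7 | (2E,6E,10E,14E,18E,22E,26E,30E,34E)-2,6,10,14,18,22,26,30,34-nonamethyl-36-(2,3,4,5-tetramethoxy-6-methylphenyl)hexatriaconta-2,6,10,14,18,22,26,30,34-nonaen-1-ol | COc1c(OC)c(OC)c(C/C=C(\C)CC/C=C(\C)CC/C=C(\C)CC/C=C(\C)CC/C=C(\C)CC/C=C(\C)CC/C=C(\C)CC/C=C(\C)CC/C=C(\C)CO)c(C)c1OC | intermediate
8 | (2S,6E,10E,14E,18E,22E,26E,30E,34E)-2,6,10,14,18,22,26,30,34-nonamethyl-36-(2,3,4,5-tetramethoxy-6-methylphenyl)hexatriaconta-6,10,14,18,22,26,30,34-octaen-1-ol | COc1c(OC)c(OC)c(C/C=C(\C)CC/C=C(\C)CC/C=C(\C)CC/C=C(\C)CC/C=C(\C)CC/C=C(\C)CC/C=C(\C)CC/C=C(\C)CCC[C@H](C)CO)c(C)c1OC | intermediate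
9 | 1-[(2E,6E,10E,14E,18E,22E,26E,30E,35S)-36-bromo-3,7,11,15,19,23,27,31,35-nonamethylhexatriaconta-2,6,10,14,18,22,26,30-octaen-1-yl]-2,3,4,5-tetramethoxy-6-methylbenzene | COc1c(OC)c(OC)c(C/C=C(\C)CC/C=C(\C)CC/C=C(\C)CC/C=C(\C)CC/C=C(\C)CC/C=C(\C)CC/C=C(\C)CC/C=C(\C)CCC[C@H](C)CBr)c(C)c1OC | intermediate
10 | prenyl bromide (1-bromo-3-methylbut-2-ene) | CC(C)=CCBr | starting material
11 | Grignard reagent of 9 (C36'–MgBr, 35'S) | COc1c(OC)c(OC)c(C/C=C(\C)CC/C=C(\C)CC/C=C(\C)CC/C=C(\C)CC/C=C(\C)CC/C=C(\C)CC/C=C(\C)CC/C=C(\C)CCC[C@H](C)C[Mg]Br)c(C)c1OC | intermediate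
12 | 1-[(2E,6E,10E,14E,18E,22E,26E,30E,35S)-3,7,11,15,19,23,27,31,35,39-decamethyltetraconta-2,6,10,14,18,22,26,30,38-nonaen-1-yl]-2,3,4,5-tetramethoxy-6-methylbenzene | COc1c(OC)c(OC)c(C/C=C(\C)CC/C=C(\C)CC/C=C(\C)CC/C=C(\C)CC/C=C(\C)CC/C=C(\C)CC/C=C(\C)CC/C=C(\C)CCC[C@H](C)CCC=C(C)C)c(C)c1OC | intermediate
13 | 2,3-dimethoxy-5-methyl-6-[(2E,6E,10E,14E,18E,22E,26E,30E,35S)-3,7,11,15,19,23,27,31,35,39-decamethyltetraconta-2,6,10,14,18,22,26,30,38-nonaen-1-yl]cyclohexa-2,5-diene-1,4-dione (CNP0144872.1) | COC1=C(OC)C(=O)C(C/C=C(\C)CC/C=C(\C)CC/C=C(\C)CC/C=C(\C)CC/C=C(\C)CC/C=C(\C)CC/C=C(\C)CC/C=C(\C)CCC[C@H](C)CCC=C(C)C)=C(C)C1=O | target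

## Step count and risks

Total step count: 7. Longest linear sequence: 7 steps (1 → 13); compounds 3 and 10 enter as purchased.

**Step 4 (key step).** The most likely failure is incomplete enantioface discrimination. The substrate is a 2-methyl-substituted allylic alcohol rather than the 3-methyl (geraniol) type for which the catalyst is best documented. Ru–H isomerisation of the allylic alcohol to the saturated aldehyde, which would then be reduced without stereocontrol, could erode the enantiomeric purity further, and high pressure could start slow saturation of remote olefins. The fallback changes the directing group to a carboxylate, for which (E)-2-methyl-2-alkenoic acids are the best-behaved substrate class. Setting out from 7, oxidation with MnO2 in CH2Cl2 would give the (E)-enal F1. Chlorite oxidation (NaClO2, NaH2PO4, excess 2-methyl-2-butene, t-BuOH–THF–H2O) would give the (E)-2-methyl-2-enoic acid F2. Hydrogenation with Ru(OAc)2[(S)-H8-BINAP] at low H2 pressure in MeOH–CH2Cl2 would give the (S)-2-methyl acid F3, and LiAlH4 in THF would reduce it, returning to the route at 8.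

**Step 3.** The likely failure is loss of site selectivity. Ene attack at the eight internal olefins (allylic chain CH2) competes statistically with the single terminal CH3, and over-oxidation to the enal is possible. The desired alcohol could then be a minor part of the converted material even at low conversion. The fallback builds the same allylic alcohol by truncation and olefination. Setting out from 6, NBS in aqueous THF (terminal selectivity from coiling of the lipophilic chain in the polar medium) would give the terminal bromohydrin F4, and K2CO3 in MeOH the terminal epoxide F5. Periodic acid in THF–H2O would cleave F5 to the C34' aldehyde F6. Wittig reaction with ethyl 2-(triphenylphosphoranylidene)propanoate would give the (E)-2-methyl enoate F7, and DIBAL-H (toluene, −78 °C) would reduce the ester, returning to the route at 7.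

**Step 6.** The likely failures are γ (SN2') attack at the tertiary terminus of the prenyl–copper intermediate, giving the 1,1-dimethylallyl isomer, and Wurtz homocoupling during magnesium insertion into a long-chain bromide. The fallback reverses the polarity. Setting out from 9, alkylation of lithiated 3-methylbut-2-enyl phenyl sulfone (n-BuLi, THF–DMPU, −78 to 0 °C), which reacts at its α-carbon, would give the C37' sulfone F8 as a mixture of epimers at C37'. Palladium-catalysed hydride desulfonylation (PdCl2(dppp), LiBHEt3, THF, 0 °C), which delivers hydride to the less substituted allyl terminus and keeps the trisubstituted olefin in place, would return to the route at 12.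

## Further compounds

F1 | step 4 | (2E,6E,10E,14E,18E,22E,26E,30E,34E)-2,6,10,14,18,22,26,30,34-nonamethyl-36-(2,3,4,5-tetramethoxy-6-methylphenyl)hexatriaconta-2,6,10,14,18,22,26,30,34-nonaenal | COc1c(OC)c(OC)c(C/C=C(\C)CC/C=C(\C)CC/C=C(\C)CC/C=C(\C)CC/C=C(\C)CC/C=C(\C)CC/C=C(\C)CC/C=C(\C)CC/C=C(\C)C=O)c(C)c1OC
F2 | step 4 | (2E,6E,10E,14E,18E,22E,26E,30E,34E)-2,6,10,14,18,22,26,30,34-nonamethyl-36-(2,3,4,5-tetramethoxy-6-methylphenyl)hexatriaconta-2,6,10,14,18,22,26,30,34-nonaenoic acid | COc1c(OC)c(OC)c(C/C=C(\C)CC/C=C(\C)CC/C=C(\C)CC/C=C(\C)CC/C=C(\C)CC/C=C(\C)CC/C=C(\C)CC/C=C(\C)CC/C=C(\C)C(=O)O)c(C)c1OC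
F3 | step 4 | (2S,6E,10E,14E,18E,22E,26E,30E,34E)-2,6,10,14,18,22,26,30,34-nonamethyl-36-(2,3,4,5-tetramethoxy-6-methylphenyl)hexatriaconta-6,10,14,18,22,26,30,34-octaenoic acid | COc1c(OC)c(OC)c(C/C=C(\C)CC/C=C(\C)CC/C=C(\C)CC/C=C(\C)CC/C=C(\C)CC/C=C(\C)CC/C=C(\C)CC/C=C(\C)CCC[C@H](C)C(=O)O)c(C)c1OC
F4 | step 3 | terminal bromohydrin of 6 (34'-bromo-35'-hydroxy-34',35'-dihydro; racemic at C34') | COc1c(OC)c(OC)c(C/C=C(\C)CC/C=C(\C)CC/C=C(\C)CC/C=C(\C)CC/C=C(\C)CC/C=C(\C)CC/C=C(\C)CC/C=C(\C)CCC(Br)C(C)(C)O)c(C)c1OC
F5 | step 3 | terminal 34',35'-epoxide of 6 (racemic at C34') | COc1c(OC)c(OC)c(C/C=C(\C)CC/C=C(\C)CC/C=C(\C)CC/C=C(\C)CC/C=C(\C)CC/C=C(\C)CC/C=C(\C)CC/C=C(\C)CCC2OC2(C)C)c(C)c1OC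
F6 | step 3 | (4E,8E,12E,16E,20E,24E,28E,32E)-4,8,12,16,20,24,28,32-octamethyl-34-(2,3,4,5-tetramethoxy-6-methylphenyl)tetratriaconta-4,8,12,16,20,24,28,32-octaenal (C34' aldehyde) | COc1c(OC)c(OC)c(C/C=C(\C)CC/C=C(\C)CC/C=C(\C)CC/C=C(\C)CC/C=C(\C)CC/C=C(\C)CC/C=C(\C)CC/C=C(\C)CCC=O)c(C)c1OC
F7 | step 3 | ethyl (2E,6E,10E,14E,18E,22E,26E,30E,34E)-2,6,10,14,18,22,26,30,34-nonamethyl-36-(2,3,4,5-tetramethoxy-6-methylphenyl)hexatriaconta-2,6,10,14,18,22,26,30,34-nonaenoate | COc1c(OC)c(OC)c(C/C=C(\C)CC/C=C(\C)CC/C=C(\C)CC/C=C(\C)CC/C=C(\C)CC/C=C(\C)CC/C=C(\C)CC/C=C(\C)CC/C=C(\C)C(=O)OCC)c(C)c1OC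
F8 | step 6 | 37'-(phenylsulfonyl) derivative of 12 (35'S; mixture of epimers at C37') | COc1c(OC)c(OC)c(C/C=C(\C)CC/C=C(\C)CC/C=C(\C)CC/C=C(\C)CC/C=C(\C)CC/C=C(\C)CC/C=C(\C)CC/C=C(\C)CCC[C@H](C)CC(C=C(C)C)S(=O)(=O)c2ccccc2)c(C)c1OC
A1 | alternative 1 | (R)-citronellyl bromide, (3R)-1-bromo-3,7-dimethyloct-6-ene | BrCC[C@H](C)CCC=C(C)C
A2 | alternative 1 | benzyl (2E,6E,10E,14E,18E,22E,26E,30E)-3,7,11,15,19,23,27,31-octamethyl-32-(phenylsulfonyl)dotriaconta-2,6,10,14,18,22,26,30-octaen-1-yl ether | c1ccccc1COC/C=C(\C)CC/C=C(\C)CC/C=C(\C)CC/C=C(\C)CC/C=C(\C)CC/C=C(\C)CC/C=C(\C)CC/C=C(\C)CS(=O)(=O)c1ccccc1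
A3 | alternative 1 | (2E,6E,10E,14E,18E,22E,26E,30E,35S)-3,7,11,15,19,23,27,31,35,39-decamethyltetraconta-2,6,10,14,18,22,26,30,38-nonaen-1-ol | OC/C=C(\C)CC/C=C(\C)CC/C=C(\C)CC/C=C(\C)CC/C=C(\C)CC/C=C(\C)CC/C=C(\C)CC/C=C(\C)CCC[C@H](C)CCC=C(C)C
A4 | alternative 2 | dimethyl squarate (3,4-dimethoxycyclobut-3-ene-1,2-dione) | COC1=C(OC)C(=O)C1=O
A5 | alternative 2 | (2E,5E,9E,13E,17E,21E,25E,29E,33E,38S)-2-iodo-6,10,14,18,22,26,30,34,38,42-decamethyltritetraconta-2,5,9,13,17,21,25,29,33,41-decaene | C/C(I)=C\C/C=C(\C)CC/C=C(\C)CC/C=C(\C)CC/C=C(\C)CC/C=C(\C)CC/C=C(\C)CC/C=C(\C)CC/C=C(\C)CCC[C@H](C)CCC=C(C)C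
A6 | alternative 2 | 4-hydroxy-2,3-dimethoxy-4-[(E)-alkenyl]cyclobut-2-en-1-one from A4 and lithiated A5 (carbinol carbon racemic, 35'S) | COC1=C(OC)C(O)(/C(C)=C/C/C=C(\C)CC/C=C(\C)CC/C=C(\C)CC/C=C(\C)CC/C=C(\C)CC/C=C(\C)CC/C=C(\C)CC/C=C(\C)CCC[C@H](C)CCC=C(C)C)C1=O
A7 | alternative 3 | (S)-sulcatyl tosylate, (2S)-6-methylhept-5-en-2-yl 4-methylbenzenesulfonate | C[C@H](OS(=O)(=O)c1ccc(C)cc1)CCC=C(C)C
A8 | alternative 3 | C34' Grignard reagent, [(4E,8E,12E,16E,20E,24E,28E,32E)-4,8,12,16,20,24,28,32-octamethyl-34-(2,3,4,5-tetramethoxy-6-methylphenyl)tetratriaconta-4,8,12,16,20,24,28,32-octaen-1-yl]magnesium bromide | COc1c(OC)c(OC)c(C/C=C(\C)CC/C=C(\C)CC/C=C(\C)CC/C=C(\C)CC/C=C(\C)CC/C=C(\C)CC/C=C(\C)CC/C=C(\C)CCC[Mg]Br)c(C)c1OC
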